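**Retrosynthetic overview**

- The strategy rests on ring A of the flavone, a benzene ring with oxygen on five adjacent carbons: methoxyls on C5, C6, C7 and C8, and the ring oxygen O1 on C8a. C5 to C8 are therefore taken as the four oxygen-bearing carbons of dimethyl squarate, and C4a/C8a as the unsubstituted C5=C6 alkene of a 2-aryl-3-methoxy-4-pyranone.
- Working backwards: the C5 and C8 methyl ethers are removed, ring A is opened at C5–C4a (thermal cyclobutenone ring expansion), and the C8–C8a bond is cut (addition of the C6-lithiated pyranone to a squarate carbonyl).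
- The pyranone (ring C) is traced to a furan: O-methylation, epoxy-ketone to hydroxypyranone rearrangement, Achmatowicz ring expansion of an aryl furyl carbinol, itself from furfural and the aryl Grignard reagent.
- Ring order: ring B is purchased, ring C is built from the furan, ring A is closed last. The target is achiral, so all stereocentres on the way are racemic and disappear.

Key step: step 8

Remark on the chemistry: lithiation of the pyranone is assumed to occur at C6, the carbon next to the ring oxygen. If C5 were attacked instead, that adduct would lead to the same 5,8-hydroquinone, because the squarate-derived four-carbon unit is symmetric.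

**Route**

Step 1
Reactants: 1 1-bromo-2,4-dimethoxybenzene; 2 furfural
Product: 4 (2,4-dimethoxyphenyl)(furan-2-yl)methanol (racemic), via 2,4-dimethoxyphenylmagnesium bromide 3 (not isolated)
Conditions: Mg, I2 (cat.), THF, reflux; then 2, 0 °C to rt; aq. NH4Cl
Reagents that add atoms: none
Why: Grignard reaction; the aryl magnesium bromide should add 1,2 to the aldehyde to give the secondary carbinol, whose new centre forms racemic and is destroyed later.

Step 2
Reactants: 4 (2,4-dimethoxyphenyl)(furan-2-yl)methanol
Product: 6 2-(2,4-dimethoxyphenyl)-6-hydroxy-2H-pyran-3(6H)-one (racemic diastereomer mixture), via Z-keto-enal 5 (not isolated)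
Conditions: mCPBA, NaHCO3, CH2Cl2, 0 °C
Reagents that add atoms: mCPBA (3-chloroperbenzoic acid), OOC(=O)c1cccc(Cl)c1
Why: Achmatowicz rearrangement; the peracid should oxidise the furan faster than the dimethoxyarene and open it to the Z-keto-enal, which the carbinol oxygen closes to the six-membered lactol, while the NaHCO3 buffer keeps the ionisable diaryl carbinol intact and the two uncontrolled stereocentres are of no consequence.

Step 3
Reactants: 6 2-(2,4-dimethoxyphenyl)-6-hydroxy-2H-pyran-3(6H)-one
Product: 7 2-(2,4-dimethoxyphenyl)-6-methoxy-2H-pyran-3(6H)-one (racemic cis/trans mixture)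
Conditions: HC(OMe)3, BF3·OEt2 (cat.), CH2Cl2, 0 °C
Reagents that add atoms: trimethyl orthoformate, COC(OC)OC
Why: Acid-catalysed acetal exchange at the anomeric carbon through the ring oxocarbenium ion (glycosidation-type O-methylation with the orthoester as methanol source and water scavenger) should cap the lactol so that the ring cannot open under the basic peroxide of the next step.

Step 4
Reactants: 7 2-(2,4-dimethoxyphenyl)-6-methoxy-2H-pyran-3(6H)-one
Product: 8 4-(2,4-dimethoxyphenyl)-2-methoxy-3,7-dioxabicyclo[4.1.0]heptan-5-one (4,5-epoxide of 7; racemic diastereomer mixture)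
Conditions: 30% aq. H2O2, NaOH (0.2 equiv), MeOH, 0 °C
Reagents that add atoms: hydrogen peroxide, OO
Why: Weitz–Scheffer nucleophilic epoxidation; hydroperoxide should add in conjugate fashion to the enone and the enolate then expels hydroxide, with attack expected anti to the acetal methoxyl although the configuration does not matter.

Step 5
Reactants: 8 4-(2,4-dimethoxyphenyl)-2-methoxy-3,7-dioxabicyclo[4.1.0]heptan-5-one
Product: 9 2-(2,4-dimethoxyphenyl)-3-hydroxy-4H-pyran-4-one
Conditions: 1 M aq. H2SO4/1,4-dioxane (1:1), 90 °C
Reagents that add atoms: none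
Why: Acid-promoted isomerisation of the alpha,beta-epoxy ketone to the enolised 1,2-dione (opening at the carbon beta to the carbonyl, then dehydration), followed by enolisation towards the aryl-bearing carbon and loss of methanol from the acetal, should give the aromatic-like 3-hydroxy-4-pyranone as in the classical furan-to-maltol synthesis, with all stereocentres removed.

Step 6
Reactants: 9 2-(2,4-dimethoxyphenyl)-3-hydroxy-4H-pyran-4-one
Product: 10 2-(2,4-dimethoxyphenyl)-3-methoxy-4H-pyran-4-one
Conditions: MeI, K2CO3, acetone, reflux
Reagents that add atoms: iodomethane, CI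
Why: Williamson O-alkylation of the acidic enolic hydroxyl, a standard transformation of 3-hydroxy-4-pyranones, should complete rings B and C with the C3 methoxyl in place.

Step 7
Reactants: 10 2-(2,4-dimethoxyphenyl)-3-methoxy-4H-pyran-4-one; 11 dimethyl squarate (3,4-dimethoxycyclobut-3-ene-1,2-dione)
Product: 13 4-[6-(2,4-dimethoxyphenyl)-5-methoxy-4-oxo-4H-pyran-2-yl]-4-hydroxy-2,3-dimethoxycyclobut-2-en-1-one (racemic), via 6-lithiopyranone 12 (not isolated)
Conditions: LiTMP (from 2,2,6,6-tetramethylpiperidine and n-BuLi), THF, −78 °C, 20 min; cannulate into 11 (1.3 equiv), THF, −78 °C; aq. NH4Cl, −78 °C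
Reagents that add atoms: none
Why: Deprotonation of the vinylic hydrogen next to the ring oxygen by the hindered, non-nucleophilic lithium amide (as in the C2-lithiation of chromones) should give an alpha-alkoxyvinyllithium that adds 1,2 to one squarate carbonyl, the standard entry to 4-hydroxycyclobutenones; inverse addition and a cold neutral quench limit double addition and acid-induced loss of methanol, and the new carbinol centre is racemic.

Step 8
Reactants: 13 4-[6-(2,4-dimethoxyphenyl)-5-methoxy-4-oxo-4H-pyran-2-yl]-4-hydroxy-2,3-dimethoxycyclobut-2-en-1-one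
Product: 16 2-(2,4-dimethoxyphenyl)-5,8-dihydroxy-3,6,7-trimethoxy-4H-chromen-4-one, via dienylketene 14 (not isolated), via 4aH-chromene-4,5-dione 15 (not isolated)
Conditions: p-xylene (degassed), 138 °C, Ar
Reagents that add atoms: none
Why: On heating, the bond between the carbonyl carbon and the carbinol carbon of the cyclobutenone should break in a conrotatory 4π electrocyclic opening to dienylketene 14, whose terminal alkene is the C5=C6 bond of the pyranone. A 6π electrocyclisation (6-endo closure of the six-membered carbocycle, ring A) then joins the electrophilic ketene carbon (future C5) to pyranone C5 (future C4a), the nucleophilic alpha-carbon of the vinylogous ester, and dienone 15, whose C4a hydrogen lies between two carbonyls, should enolise at once to the aromatic 5,8-hydroquinone. The closest known reaction type is the thermal ring expansion of 4-alkenyl- and 4-heteroaryl-4-hydroxycyclobutenones from squarate esters to hydroquinones (Moore rearrangement). The only new stereocentre, C4a of 15, is transient and is erased by the tautomerisation, so no stereocontrol is needed. The selectivity required is torquoselectivity in the ring opening: the hydroxyl on the sp3 carbon, as the donor substituent, should rotate outward, which places the pyranonyl group next to the ketene, and closure onto pyranone C5 is then the only six-membered option. The squarate delivers C5 to C8 already oxygenated, and degassed solvent protects the electron-rich hydroquinone from oxidation to the 5,8-quinone.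

Step 9
Reactants: 16 2-(2,4-dimethoxyphenyl)-5,8-dihydroxy-3,6,7-trimethoxy-4H-chromen-4-one
Product: 17 2-(2,4-dimethoxyphenyl)-3,5,6,7,8-pentamethoxy-4H-chromen-4-one (3,5,6,7,8,2',4'-heptamethoxyflavone)
Conditions: Me2SO4 (excess), K2CO3, acetone, reflux, Ar
Reagents that add atoms: dimethyl sulfate, COS(=O)(=O)OC
Why: Williamson O-methylation of both phenolic hydroxyls; the C5 hydroxyl is hydrogen-bonded to the C4 carbonyl and should need excess reagent and prolonged reflux, as is routine for 5-hydroxyflavones, while argon (and an aqueous Na2S2O4 wash of crude 16 beforehand if any quinone is seen) keeps the substrate in the hydroquinone state.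

**Compound list**

1 | 1-bromo-2,4-dimethoxybenzene | COc1ccc(Br)c(OC)c1 | starting material
2 | furfural | O=Cc1ccco1 | starting material
3 | 2,4-dimethoxyphenylmagnesium bromide | COc1ccc([Mg]Br)c(OC)c1 | intermediate
4 | (2,4-dimethoxyphenyl)(furan-2-yl)methanol, racemic | COc1ccc(C(O)c2ccco2)c(OC)c1 | intermediate
5 | (Z)-5-(2,4-dimethoxyphenyl)-5-hydroxy-4-oxopent-2-enal, racemic | COc1ccc(C(O)C(=O)/C=C\C=O)c(OC)c1 | intermediate
6 | 2-(2,4-dimethoxyphenyl)-6-hydroxy-2H-pyran-3(6H)-one, racemic diastereomer mixture | COc1ccc(C2OC(O)C=CC2=O)c(OC)c1 | intermediate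
7 | 2-(2,4-dimethoxyphenyl)-6-methoxy-2H-pyran-3(6H)-one, racemic cis/trans mixture | COc1ccc(C2OC(OC)C=CC2=O)c(OC)c1 | intermediate
8 | 4-(2,4-dimethoxyphenyl)-2-methoxy-3,7-dioxabicyclo[4.1.0]heptan-5-one, racemic diastereomer mixture | COc1ccc(C2OC(OC)C3OC3C2=O)c(OC)c1 | intermediate
9 | 2-(2,4-dimethoxyphenyl)-3-hydroxy-4H-pyran-4-one | COc1ccc(-c2occc(=O)c2O)c(OC)c1 | intermediate
10 | 2-(2,4-dimethoxyphenyl)-3-methoxy-4H-pyran-4-one | COc1ccc(-c2occc(=O)c2OC)c(OC)c1 | intermediate
11 | dimethyl squarate (3,4-dimethoxycyclobut-3-ene-1,2-dione) | COC1=C(OC)C(=O)C1=O | starting material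
12 | [6-(2,4-dimethoxyphenyl)-5-methoxy-4-oxo-4H-pyran-2-yl]lithium | COc1ccc(-c2oc([Li])cc(=O)c2OC)c(OC)c1 | intermediate
13 | 4-[6-(2,4-dimethoxyphenyl)-5-methoxy-4-oxo-4H-pyran-2-yl]-4-hydroxy-2,3-dimethoxycyclobut-2-en-1-one, racemic | COc1ccc(-c2oc(C3(O)C(OC)=C(OC)C3=O)cc(=O)c2OC)c(OC)c1 | intermediate
14 | (Z)-4-[6-(2,4-dimethoxyphenyl)-5-methoxy-4-oxo-4H-pyran-2-yl]-4-hydroxy-2,3-dimethoxybuta-1,3-dien-1-one (dienylketene, pyranonyl group cis to the ketene) | O=C=C(OC)/C(OC)=C(O)\c1cc(=O)c(OC)c(-c2ccc(OC)cc2OC)o1 | intermediate
15 | 2-(2,4-dimethoxyphenyl)-8-hydroxy-3,6,7-trimethoxy-4aH-chromene-4,5-dione, racemic | COc1ccc(C2=C(OC)C(=O)C3C(=O)C(OC)=C(OC)C(O)=C3O2)c(OC)c1 | intermediate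
16 | 2-(2,4-dimethoxyphenyl)-5,8-dihydroxy-3,6,7-trimethoxy-4H-chromen-4-one | COc1ccc(-c2oc3c(O)c(OC)c(OC)c(O)c3c(=O)c2OC)c(OC)c1 | intermediate
17 | 2-(2,4-dimethoxyphenyl)-3,5,6,7,8-pentamethoxy-4H-chromen-4-one | COc1ccc(-c2oc3c(OC)c(OC)c(OC)c(OC)c3c(=O)c2OC)c(OC)c1 | target

**Step count**

Total step count: 9. Longest linear sequence: 9 steps (1 and 2 to 17; dimethyl squarate 11 enters as a purchased reagent).

**Steps most likely to fail and fallbacks**

1. Step 8 (thermal ring expansion).
   - What may go wrong: the hydroxyl may rotate inward, so that the ketene is trapped by the free hydroxyl as a butenolide. The 6π closure onto the weakly aromatic pyranone alkene may be slow enough for the dienylketene to decompose. The hydroquinone may oxidise to the quinone during heating and isolation.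
   - Fallback, setting out from 13 and returning at 17: the tertiary hydroxyl is capped first (MeI, Ag2O, K2CO3, MeCN, rt) to give 4-[6-(2,4-dimethoxyphenyl)-5-methoxy-4-oxo-4H-pyran-2-yl]-2,3,4-trimethoxycyclobut-2-en-1-one F1. This removes the internal ketene trap while the methoxyl still rotates outward. Thermolysis of F1 in degassed toluene or p-xylene should then give the air-stable, chelated phenol 2-(2,4-dimethoxyphenyl)-5-hydroxy-3,6,7,8-tetramethoxy-4H-chromen-4-one F2 with the C8 methoxyl already in place. Methylation of the single remaining C5 hydroxyl (Me2SO4, K2CO3, acetone, reflux) gives 17.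

2. Step 7 (lithiation and squarate addition).
   - What may go wrong: competing deprotonation on the dimethoxyphenyl ring between its two methoxyls; attack of the lithiated pyranone on unmetalated pyranone; ring opening of a C5-lithiated species; double addition to the squarate.
   - Fallback, setting out from 10 and returning at 13: the metalation is separated from the carbonyl addition. Zincation of 10 with TMPZnCl·LiCl (THF, rt) should give the configurationally and thermally stable chloro[6-(2,4-dimethoxyphenyl)-5-methoxy-4-oxo-4H-pyran-2-yl]zinc F3. Quenching with I2 gives 2-(2,4-dimethoxyphenyl)-6-iodo-3-methoxy-4H-pyran-4-one F4, which can be purified. Iodine–magnesium exchange with i-PrMgCl·LiCl (THF, −40 °C) then generates chloro[6-(2,4-dimethoxyphenyl)-5-methoxy-4-oxo-4H-pyran-2-yl]magnesium F5 cleanly and regiospecifically in the absence of amide base. F5 is added to dimethyl squarate 11 at −40 °C and quenched with aq. NH4Cl to give 13.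

3. Step 4 (alkaline epoxidation).
   - What may go wrong: under basic peroxide, removal of the acidic C2 hydrogen (flanked by the ketone, the ring oxygen and the aryl group) may trigger enolate-driven loss of methoxide or oxidative degradation instead of clean conjugate epoxidation.
   - Fallback, setting out from 7 and returning at 9: the oxygen is introduced under neutral conditions by dihydroxylation of the enone (OsO4 cat., NMO, citric acid, t-BuOH/H2O, rt) to give 2-(2,4-dimethoxyphenyl)-4,5-dihydroxy-6-methoxyoxan-3-one F6. On the same acid treatment as in step 5 (1 M aq. H2SO4/1,4-dioxane, 90 °C), F6 should lose water (beta-elimination to the enolised 1,2-dione) and methanol to give 9 directly, bypassing epoxide 8.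

**Further compounds**

F1 | step 8 | 4-[6-(2,4-dimethoxyphenyl)-5-methoxy-4-oxo-4H-pyran-2-yl]-2,3,4-trimethoxycyclobut-2-en-1-one, racemic | COc1ccc(-c2oc(C3(OC)C(OC)=C(OC)C3=O)cc(=O)c2OC)c(OC)c1
F2 | step 8 | 2-(2,4-dimethoxyphenyl)-5-hydroxy-3,6,7,8-tetramethoxy-4H-chromen-4-one | COc1ccc(-c2oc3c(OC)c(OC)c(OC)c(O)c3c(=O)c2OC)c(OC)c1
F3 | step 7 | chloro[6-(2,4-dimethoxyphenyl)-5-methoxy-4-oxo-4H-pyran-2-yl]zinc | COc1ccc(-c2oc([Zn]Cl)cc(=O)c2OC)c(OC)c1
F4 | step 7 | 2-(2,4-dimethoxyphenyl)-6-iodo-3-methoxy-4H-pyran-4-one | COc1ccc(-c2oc(I)cc(=O)c2OC)c(OC)c1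
F5 | step 7 | chloro[6-(2,4-dimethoxyphenyl)-5-methoxy-4-oxo-4H-pyran-2-yl]magnesium | COc1ccc(-c2oc([Mg]Cl)cc(=O)c2OC)c(OC)c1
F6 | step 4 | 2-(2,4-dimethoxyphenyl)-4,5-dihydroxy-6-methoxyoxan-3-one, racemic diastereomer mixture | COc1ccc(C2OC(OC)C(O)C(O)C2=O)c(OC)c1
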